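(The data stem from a simulated flask for an exercise; scatter was added.)

The rate constants are not given, so we bracket the dusk flask with its charges and readings.

| setting | dusk | noon | flask |
|---|---|---|---|
| substrate | 0.050 M (fed, over 5.0 h) | 0.025 M (fed, over 5.0 h) | 0.050 M (fed, over 5.0 h) |
| coupling partner | 1 equiv | 1 equiv | 1.00 equiv |
| remark | the very flask that is asked about, followed so far; the fed solution adds 0.25 times the starting volume | run made earlier; the fed solution adds 0.25 times the starting volume | the fed solution adds 0.25 times the starting volume |
| time |  |  | 12 d |

| run | time / d | product / % | substrate / % |
|---|---|---|---|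
| dusk | 0.250 | 28.9 | 71.2 |
| dusk | 0.833 | 40.6 | 60.1 |
| dusk | 1.25 | 44.1 | 56.7 |
| dusk | 2.08 | 44.5 | 53.8 |
| dusk | 3.00 | 44.0 | 54.9 |
| dusk | 4.00 | 43.5 | 55.8 |
| dusk | 5.00 | 45.2 | 54.6 |
| noon | 1.04 | 39.6 | 63.2 |
| noon | 1.67 | 42.9 | 57.0 |
| noon | 2.00 | 41.4 | 56.6 |
| noon | 3.00 | 43.6 | 55.5 |
| noon | 5.00 | 45.8 | 55.9 |
| noon | 8.00 | 44.9 | 53.0 |
| noon | 12.0 | 47.6 | 54.1 |

(standard deviation of a reading: 1 percentage point)

- charges are per starting volume, the dose included; the dosed solution carries all of it
- the reaction counts as stopped when no species that holds the substrate changes by six tenths of a point or more over the second half of the time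

* which holds at 12 d: what has brought the reaction to rest, or that it has not come to rest (forward and back rates have come level / the coupling partner has run out first / it is still moving / all of the substrate has reacted)
* product at 12 d, in percent of the substrate charged

From above, the clean case is the zero of our scale: at 1.00 equiv, each coupling partner charged could give one product, or 100% of the substrate. The readings tighten this. The noon run, at half the charge, has reached the asked time, and its last 3 product readings average 46.1%, which we take as the top of our bracket, a reading from another charge and not a proven limit. From below, the last 4 dusk readings average 44.3%, flat within the scatter of 1 percentage point.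

The middle of this bracket is our reckoning. It gives the partner yield φ, the product made per coupling partner charged, as 45.2%. No reading shows the coupling partner, so we leave open whether the remainder is gone or waiting.

The forecast says 45%, with a range of 43.5% to 46.8%. Its value lies above the low end of our bracket and below the top. It expects that forward and back rates have come level, reasoning: “It fits a balanced reversible exchange”.

The flask gives 45.1%, and the coupling partner has run out first.

    substrate + coupling partner → product, rate k1*[substrate]*[coupling partner]^1.5 (k = 0.0140 M⁻¹·⁵ s⁻¹)
    2 coupling partner → homo dimer (k = 8.90 × 10⁻⁴ M⁻¹ s⁻¹)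

In the flask at 0.184 d, the half-life of substrate by coupling is 0.42 d; at 12.0 d, with 0.075% of the coupling partner, the limiting reagent here, left unbound, it is 3500 d, far longer than the 12 d asked. The flask's φ is 45.1%. Carried to the neighbour flask with 1.70 equiv, our φ would give 76.8% product; that flask gives 56.9%, a partner yield of 33.5%.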